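**Strategy.** Gustastatin is a depside whose acyl ring A (C1 carboxyl, 2‑OH, 4‑OMe, C6 2‑oxoheptyl) is a folded polyketide. Instead of esterifying two finished arenes, the depside C(=O)–O bond is made first and ring A is built on it. An open‑chain diketo‑dioxinone is thermolysed to an acylketene, the 4‑OH of the ring‑B phenol adds to it, and the resulting aryl 3,5,7‑trioxo ester closes C2→C7 (aldol, dehydration) to the resorcylate. One operation thus forms the hindered ester bond and the C1–C6 bond of ring A. The precursor carries the side‑chain ketone as a dioxolane; the same dioxinone, aromatised by base without a nucleophile, also supplies ring B.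

Key step: step 9

Remark: the target has no stereogenic element (it is achiral), so no stereocentre has to be set or preserved. Compounds 1 and 4 are taken as commercial.

Step 1
Reactants: 1 ethyl 3-oxooctanoate
Product: 2 ethyl 2-(2-pentyl-1,3-dioxolan-2-yl)acetate
Conditions: ethylene glycol, p-TsOH (cat.), PhMe, reflux, Dean–Stark
Reagents that add atoms: ethylene glycol, OCCO
Why: Acid-catalysed ketalisation of the ketone of a β-keto ester with azeotropic removal of water should mask the future side-chain ketone, which is needed so that only one aldol mode exists later.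

Step 2
Reactants: 2 ethyl 2-(2-pentyl-1,3-dioxolan-2-yl)acetate
Product: 3 N-methoxy-N-methyl-2-(2-pentyl-1,3-dioxolan-2-yl)acetamide
Conditions: MeNH(OMe)·HCl, i-PrMgCl, THF, −20 to 0 °C
Reagents that add atoms: N,O-dimethylhydroxylamine hydrochloride, CNOC.Cl
Why: Aminolysis of the ester by the weakly basic magnesium amide of N,O-dimethylhydroxylamine (Weinreb amide formation) should proceed without touching the ketal.

Step 3
Reactants: 4 2,2,6-trimethyl-4H-1,3-dioxin-4-one
Product: 5 2,2-dimethyl-6-(2-oxopropyl)-4H-1,3-dioxin-4-one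
Conditions: LiHMDS (2 equiv), THF, −78 °C; AcCl (0.5 equiv relative to enolate); aq. NH4Cl
Reagents that add atoms: acetyl chloride, CC(=O)Cl
Why: The lithium dienolate of the dioxinone is C-acylated at its γ-carbon (vinylogous Claisen acylation), the excess enolate serving to deprotonate the more acidic keto-dioxinone product.

Step 4
Reactants: 5 2,2-dimethyl-6-(2-oxopropyl)-4H-1,3-dioxin-4-one; 3 N-methoxy-N-methyl-2-(2-pentyl-1,3-dioxolan-2-yl)acetamide
Product: 6 2,2-dimethyl-6-[2,4-dioxo-5-(2-pentyl-1,3-dioxolan-2-yl)pentyl]-4H-1,3-dioxin-4-one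
Conditions: LDA (2.2 equiv), THF, −78 °C; then 3, −78 to −40 °C; aq. NH4Cl
Reagents that add atoms: none
Why: The dianion of 5 reacts at its terminal, more basic carbon with the Weinreb amide (crossed Claisen condensation), and the chelated tetrahedral adduct should release the 1,3-diketone only on quench, which prevents over-addition.

Step 5
Reactants: 6 2,2-dimethyl-6-[2,4-dioxo-5-(2-pentyl-1,3-dioxolan-2-yl)pentyl]-4H-1,3-dioxin-4-one
Product: 7 7-hydroxy-2,2-dimethyl-5-[(2-pentyl-1,3-dioxolan-2-yl)methyl]-4H-1,3-benzodioxin-4-one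
Conditions: Et3N (3 equiv), CH2Cl2, rt
Reagents that add atoms: none
Why: At room temperature the dioxinone ring stays intact, its nucleophilic C5 adds to the distal chain ketone in a 6-exo-trig aldol closure and dehydration with tautomerisation (base-mediated cycloaromatisation of a diketo-dioxinone) should give the acetonide-bridged resorcylate, in which the carboxyl and the ortho hydroxyl are tied up and only the para hydroxyl is free, the dioxolane leaving no other six-membered aldol mode open.

Step 6
Reactants: 7 7-hydroxy-2,2-dimethyl-5-[(2-pentyl-1,3-dioxolan-2-yl)methyl]-4H-1,3-benzodioxin-4-one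
Product: 8 7-(benzyloxy)-2,2-dimethyl-5-[(2-pentyl-1,3-dioxolan-2-yl)methyl]-4H-1,3-benzodioxin-4-one
Conditions: BnBr, K2CO3, acetone, reflux
Reagents that add atoms: benzyl bromide, BrCc1ccccc1
Why: Williamson etherification can only occur at the single free phenol, so the site of benzylation is fixed by the acetonide bridge and not by relative acidity.

Step 7
Reactants: 8 7-(benzyloxy)-2,2-dimethyl-5-[(2-pentyl-1,3-dioxolan-2-yl)methyl]-4H-1,3-benzodioxin-4-one
Product: 10 methyl 4-(benzyloxy)-2-methoxy-6-[(2-pentyl-1,3-dioxolan-2-yl)methyl]benzoate, via 2-hydroxy methyl ester 9 (not isolated)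
Conditions: K2CO3, MeOH, rt to 40 °C; evaporate; then MeI, K2CO3, DMF, 50 °C
Reagents that add atoms: methanol, CO; iodomethane, CI
Why: Methoxide opens the benzodioxinone at its carbonyl (transesterification) with loss of acetone to give the methyl salicylate 9 as its phenoxide, which should then be methylated by the small electrophile on warming in DMF (Williamson etherification) despite its hydrogen bond to the ester.

Step 8
Reactants: 10 methyl 4-(benzyloxy)-2-methoxy-6-[(2-pentyl-1,3-dioxolan-2-yl)methyl]benzoate
Product: 11 methyl 4-hydroxy-2-methoxy-6-[(2-pentyl-1,3-dioxolan-2-yl)methyl]benzoate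
Conditions: H2 (1 atm), Pd/C, EtOAc, rt
Reagents that add atoms: none
Why: Hydrogenolysis of the benzyl aryl ether should free the 4-OH under neutral conditions that leave the ketal, both methyl groups and the ester untouched.

Step 9
Reactants: 6 2,2-dimethyl-6-[2,4-dioxo-5-(2-pentyl-1,3-dioxolan-2-yl)pentyl]-4H-1,3-dioxin-4-one; 11 methyl 4-hydroxy-2-methoxy-6-[(2-pentyl-1,3-dioxolan-2-yl)methyl]benzoate
Product: 14 3-methoxy-4-(methoxycarbonyl)-5-[(2-pentyl-1,3-dioxolan-2-yl)methyl]phenyl 2,4-dihydroxy-6-[(2-pentyl-1,3-dioxolan-2-yl)methyl]benzoate, via acylketene 12 (not isolated), via aryl trioxo ester 13 (not isolated)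
Conditions: 11 (1.3 equiv), PhMe (concentrated), 110 °C; then Et3N, CH2Cl2, 0 °C to rt
Reagents that add atoms: none
Why: At 110 °C dioxinone 6 loses acetone by retro-hetero-Diels–Alder reaction to give acylketene 12, and the only free hydroxyl of 11 (its 4-OH) adds across the ketene to give aryl trioxo ester 13, so the depside C(=O)–O bond is made on an unhindered acyl carbon before ring A exists. Triethylamine then enolises C2 of 13, which attacks the C7 ketone in a favoured 6-exo-trig aldol closure (6-(enolendo)-exo-trig for the C3 ketone enolate), and E1cB dehydration with tautomerisation aromatises the new carbocycle to ring A (chain C2 becomes C1, chain C7 becomes C6). The closest known reaction type is the sequence of dioxinone thermolysis, ketene trapping by an alcohol and aldol aromatisation used for resorcylate esters, here run with a phenol as the trapping nucleophile. No stereocentre is formed. The step needs intermolecular phenol trapping to beat capture of the ketene by its own enol (secured by an excess of 11 at high concentration), a single aldol mode (secured by the dioxolane, which removes the C9 carbonyl that would allow a C4-to-C9 closure) and retention of the aryl ester (secured by an alkoxide-free amine base at or below room temperature).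

Step 10
Reactants: 14 3-methoxy-4-(methoxycarbonyl)-5-[(2-pentyl-1,3-dioxolan-2-yl)methyl]phenyl 2,4-dihydroxy-6-[(2-pentyl-1,3-dioxolan-2-yl)methyl]benzoate
Product: 15 3-methoxy-4-(methoxycarbonyl)-5-[(2-pentyl-1,3-dioxolan-2-yl)methyl]phenyl 2-hydroxy-4-methoxy-6-[(2-pentyl-1,3-dioxolan-2-yl)methyl]benzoate
Conditions: MeI (1.05 equiv), K2CO3 (1.1 equiv), dry acetone, rt
Reagents that add atoms: iodomethane, CI
Why: Williamson methylation should occur only at the more acidic, non-chelated 4-OH of ring A, since the 2-OH is locked in a hydrogen bond to the depside carbonyl and ring B has no free phenol.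

Step 11
Reactants: 15 3-methoxy-4-(methoxycarbonyl)-5-[(2-pentyl-1,3-dioxolan-2-yl)methyl]phenyl 2-hydroxy-4-methoxy-6-[(2-pentyl-1,3-dioxolan-2-yl)methyl]benzoate
Product: 16 gustastatin (3-methoxy-4-(methoxycarbonyl)-5-(2-oxoheptyl)phenyl 2-hydroxy-4-methoxy-6-(2-oxoheptyl)benzoate)
Conditions: 1 M aq. HCl, THF, 0 °C to rt
Reagents that add atoms: water, O
Why: Acid-catalysed hydrolysis of both dioxolanes (ketal deprotection) should release the two ketones, and dilute acid at or below room temperature is chosen because the methyl and aryl benzoates survive it and enol lactonisation of a freed ketone onto the neighbouring ester (isocoumarin formation) needs much harsher acid.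

**Compound list**

1 | ethyl 3-oxooctanoate | CCCCCC(=O)CC(=O)OCC | starting material
2 | ethyl 2-(2-pentyl-1,3-dioxolan-2-yl)acetate | CCCCCC1(CC(=O)OCC)OCCO1 | intermediate
3 | N-methoxy-N-methyl-2-(2-pentyl-1,3-dioxolan-2-yl)acetamide | CCCCCC1(CC(=O)N(C)OC)OCCO1 | intermediate
4 | 2,2,6-trimethyl-4H-1,3-dioxin-4-one | CC1=CC(=O)OC(C)(C)O1 | starting material
5 | 2,2-dimethyl-6-(2-oxopropyl)-4H-1,3-dioxin-4-one | CC(=O)CC1=CC(=O)OC(C)(C)O1 | intermediate
6 | 2,2-dimethyl-6-[2,4-dioxo-5-(2-pentyl-1,3-dioxolan-2-yl)pentyl]-4H-1,3-dioxin-4-one | CCCCCC1(CC(=O)CC(=O)CC2=CC(=O)OC(C)(C)O2)OCCO1 | intermediate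
7 | 7-hydroxy-2,2-dimethyl-5-[(2-pentyl-1,3-dioxolan-2-yl)methyl]-4H-1,3-benzodioxin-4-one | CC1(C)OC(=O)c2c(CC3(CCCCC)OCCO3)cc(O)cc2O1 | intermediate
8 | 7-(benzyloxy)-2,2-dimethyl-5-[(2-pentyl-1,3-dioxolan-2-yl)methyl]-4H-1,3-benzodioxin-4-one | CC1(C)OC(=O)c2c(CC3(CCCCC)OCCO3)cc(OCc3ccccc3)cc2O1 | intermediate
9 | methyl 4-(benzyloxy)-2-hydroxy-6-[(2-pentyl-1,3-dioxolan-2-yl)methyl]benzoate | CCCCCC1(Cc2cc(OCc3ccccc3)cc(O)c2C(=O)OC)OCCO1 | intermediate
10 | methyl 4-(benzyloxy)-2-methoxy-6-[(2-pentyl-1,3-dioxolan-2-yl)methyl]benzoate | CCCCCC1(Cc2cc(OCc3ccccc3)cc(OC)c2C(=O)OC)OCCO1 | intermediate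
11 | methyl 4-hydroxy-2-methoxy-6-[(2-pentyl-1,3-dioxolan-2-yl)methyl]benzoate | CCCCCC1(Cc2cc(O)cc(OC)c2C(=O)OC)OCCO1 | intermediate
12 | 3,5,7-trioxo-8-(2-pentyl-1,3-dioxolan-2-yl)oct-1-en-1-one (acylketene) | CCCCCC1(CC(=O)CC(=O)CC(=O)C=C=O)OCCO1 | intermediate
13 | 3-methoxy-4-(methoxycarbonyl)-5-[(2-pentyl-1,3-dioxolan-2-yl)methyl]phenyl 3,5,7-trioxo-8-(2-pentyl-1,3-dioxolan-2-yl)octanoate | CCCCCC1(CC(=O)CC(=O)CC(=O)CC(=O)Oc2cc(CC3(CCCCC)OCCO3)c(C(=O)OC)c(OC)c2)OCCO1 | intermediate
14 | 3-methoxy-4-(methoxycarbonyl)-5-[(2-pentyl-1,3-dioxolan-2-yl)methyl]phenyl 2,4-dihydroxy-6-[(2-pentyl-1,3-dioxolan-2-yl)methyl]benzoate | CCCCCC1(Cc2cc(O)cc(O)c2C(=O)Oc2cc(CC3(CCCCC)OCCO3)c(C(=O)OC)c(OC)c2)OCCO1 | intermediate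
15 | 3-methoxy-4-(methoxycarbonyl)-5-[(2-pentyl-1,3-dioxolan-2-yl)methyl]phenyl 2-hydroxy-4-methoxy-6-[(2-pentyl-1,3-dioxolan-2-yl)methyl]benzoate | CCCCCC1(Cc2cc(OC)cc(O)c2C(=O)Oc2cc(CC3(CCCCC)OCCO3)c(C(=O)OC)c(OC)c2)OCCO1 | intermediate
16 | gustastatin | CCCCCC(=O)Cc1cc(OC)cc(O)c1C(=O)Oc1cc(CC(=O)CCCCC)c(C(=O)OC)c(OC)c1 | target

**Step count and risks**

Total step count: 11. Longest linear sequence: 10 steps (steps 1, 2, 4, 5, 6, 7, 8, 9, 10, 11).

Steps most likely to fail:

1. Step 9. The acylketene may be captured by its own enol oxygen (pyranone closure) faster than by the electron-poor phenol, or the aryl trioxo ester may lose its phenoxide by acyl transfer before the aldol closure. The fallback makes ring A first and forms the ester by acyl transfer from a benzodioxinone that the route already holds. It sets out from 8 and 11 and comes back at 14. The sodium phenoxide of 11 (NaH, DMF, rt to 60 °C) adds to the benzodioxinone carbonyl of 8, and collapse with loss of acetone should give 3-methoxy-4-(methoxycarbonyl)-5-[(2-pentyl-1,3-dioxolan-2-yl)methyl]phenyl 4-(benzyloxy)-2-hydroxy-6-[(2-pentyl-1,3-dioxolan-2-yl)methyl]benzoate F1. Hydrogenolysis of F1 (H2, Pd/C, EtOAc, rt) removes the benzyl ether without touching the aryl ester and gives 14. The route continues with step 10.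

2. Step 4. Proton transfer from the α-CH2 of the Weinreb amide to the dianion, followed by E1cB opening of the dioxolane, may compete with addition to the hindered amide carbonyl. The fallback replaces the Claisen condensation by an aldol addition and oxidation. It sets out from 2 and comes back at 6. Ester 2 is reduced (DIBAL-H, CH2Cl2, −78 °C) to 2-(2-pentyl-1,3-dioxolan-2-yl)acetaldehyde F2. The dianion of 5 (LDA, THF, −78 °C) adds to F2 much faster than it can deprotonate it and should give racemic 6-[4-hydroxy-2-oxo-5-(2-pentyl-1,3-dioxolan-2-yl)pentyl]-2,2-dimethyl-4H-1,3-dioxin-4-one F3. Dess–Martin oxidation of F3 removes the temporary stereocentre and gives 6.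

3. Step 10. Under carbonate the ring-A 2-phenoxide may reversibly expel the ring-B phenoxide from the activated aryl ester, and methylation of that phenoxide would make the cleavage permanent; over-methylation at the chelated 2-OH is a second loss channel. The fallback places the methyl ether on ring A before the depside bond exists. It sets out from 7 and comes back at 15. The only free phenol of 7 is methylated (MeI, K2CO3, acetone, reflux) to 7-methoxy-2,2-dimethyl-5-[(2-pentyl-1,3-dioxolan-2-yl)methyl]-4H-1,3-benzodioxin-4-one F4. The sodium phenoxide of 11 (NaH, DMF, rt to 60 °C) then opens the benzodioxinone carbonyl of F4 with loss of acetone and should give 15 directly. The route continues with step 11.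

Further compounds
F1 | step 9 | 3-methoxy-4-(methoxycarbonyl)-5-[(2-pentyl-1,3-dioxolan-2-yl)methyl]phenyl 4-(benzyloxy)-2-hydroxy-6-[(2-pentyl-1,3-dioxolan-2-yl)methyl]benzoate | CCCCCC1(Cc2cc(OCc3ccccc3)cc(O)c2C(=O)Oc2cc(CC3(CCCCC)OCCO3)c(C(=O)OC)c(OC)c2)OCCO1
F2 | step 4 | 2-(2-pentyl-1,3-dioxolan-2-yl)acetaldehyde | CCCCCC1(CC=O)OCCO1
F3 | step 4 | 6-[4-hydroxy-2-oxo-5-(2-pentyl-1,3-dioxolan-2-yl)pentyl]-2,2-dimethyl-4H-1,3-dioxin-4-one (racemic) | CCCCCC1(CC(O)CC(=O)CC2=CC(=O)OC(C)(C)O2)OCCO1
F4 | step 10 | 7-methoxy-2,2-dimethyl-5-[(2-pentyl-1,3-dioxolan-2-yl)methyl]-4H-1,3-benzodioxin-4-one | CC1(C)OC(=O)c2c(CC3(CCCCC)OCCO3)cc(OC)cc2O1
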